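**Retrosynthetic overview**
- The target is taken back to its C2 ketone; a last, substrate-controlled hydride reduction sets C2.
- The ketone is cut into two achiral pieces that are joined in one flask: C1–C6 by rhodium-catalysed asymmetric alkenyl addition to a ketone, then C3–C4 by intramolecular aldol addition.
- Pieces: C7–C1–C2–C3 is 2,3-dioxobutane-1,4-diyl dibenzoate, with both benzoates already in place; C4–C5=C6 is a (Z)-3-borylpropenal made from propynal diethyl acetal.
- Enabling feature: at the C2-ketone level the C1–C2–C3 half of the ring is a twofold-symmetric 1,2-dione. C1=O is the electrophile for C6, and C2=O then makes C3, the only enolisable carbon left, the nucleophile for C4. The cis C4–C5=C6 unit with oxygen on C4 is a Z-β-formylvinyl unit.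
- Ring order: the cyclohexene is the only ring and is closed by the aldol; no protecting groups are used.

Key step: step 4

Remark: the target SMILES is read as (1S,2S,3R,4S). C1 is the quaternary carbinol carbon, C2, C3 and C4 carry OH, OBz and OH, C5=C6 is the alkene and C7 is the exocyclic CH2. Compounds 1, 2, 4 and 5 are taken as commercial.

**Step 1**
Reactants: 1 1,4-dibromobutane-2,3-dione; 2 sodium benzoate
Product: 3 2,3-dioxobutane-1,4-diyl dibenzoate
Conditions: sodium benzoate (2.1 equiv. in total), DMF, 0 to 20 °C
Reagents that add atoms: sodium benzoate (the second equivalent of 2), [Na+].[O-]C(=O)c1ccccc1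
Why: Twofold carboxylate displacement of an α-bromo ketone (phenacyl-ester-type substitution) should be fast at both CH2Br groups, each of which is activated by the adjacent 1,2-dione and takes up one equivalent of benzoate; no stereocentre is formed.

**Step 2**
Reactants: 4 3,3-diethoxyprop-1-yne; 5 pinacolborane
Product: 6 (Z)-2-(3,3-diethoxyprop-1-en-1-yl)-4,4,5,5-tetramethyl-1,3,2-dioxaborolane
Conditions: [RhCl(cod)]2 (1.5 mol%), P(iPr)3 (6 mol%), Et3N (1 equiv.), 4 (1.2 equiv.), cyclohexane, 20 °C
Reagents that add atoms: none
Why: Rhodium-catalysed trans-hydroboration of a terminal alkyne (through a rhodium vinylidene) should place boron on the terminal carbon cis to the acetal carbon, which fixes the Z geometry needed later for ring closure; the acetal is inert.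

**Step 3**
Reactants: 6 (Z)-2-(3,3-diethoxyprop-1-en-1-yl)-4,4,5,5-tetramethyl-1,3,2-dioxaborolane
Product: 7 (Z)-3-(4,4,5,5-tetramethyl-1,3,2-dioxaborolan-2-yl)prop-2-enal
Conditions: Amberlyst-15 (H+ form), THF/H2O 10:1, 0 °C; resin filtered off, solution dried and used at once
Reagents that add atoms: water, O
Why: Mild acid-catalysed hydrolysis of an allylic acetal, which ionises much faster than the pinacol boronate hydrolyses; low temperature and immediate use are meant to preserve the Z geometry, which the cis carbonyl-oxygen-to-boron contact should also favour.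

**Step 4**
Reactants: 3 2,3-dioxobutane-1,4-diyl dibenzoate; 7 (Z)-3-(4,4,5,5-tetramethyl-1,3,2-dioxaborolan-2-yl)prop-2-enal
Product: 9 [(1S,3R,4S)-3-(benzoyloxy)-1,4-dihydroxy-2-oxocyclohex-5-en-1-yl]methyl benzoate, via Z-hydroxy-enal adduct 8 (not isolated)
Conditions: [RhCl(C2H4)2]2 (2.5 mol%), (R,R)-Ph-bod* or its antipode (5.5 mol%; the antipode that gives Re-face delivery is used), KOH (5 mol%), 3 (1.5 equiv.), toluene/H2O 20:1, 20 °C, slow addition of 7; then Et3N (0.5 equiv.), 0 °C, same flask
Reagents that add atoms: none
Why: Proposed new method: the hydroxorhodium–diene complex (monovalent rhodium) should transmetalate with 7 with retention of the Z geometry, the alkenylrhodium should insert one of the two homotopic, highly electrophilic carbonyl groups of 3 (C1–C6 bond, giving 8 after hydrolysis of the rhodium alkoxide), and triethylamine should then enolise the remaining ketone towards C3 for an intramolecular aldol addition to the cis formyl group (C3–C4 bond). The closest known reaction types are the rhodium-catalysed asymmetric 1,2-addition of aryl- and alkenylboron reagents to 1,2-diketones and the rhodium-catalysed addition–aldol annulations of 2-formylarylboronic acids; new is their union into a [3+3] annulation with a formyl-bearing Z-alkenylboronate. The cyclohexene closes by a 6-(enolendo)-exo-trig aldol, which is possible only because C6 and C4 are cis on the C5=C6 bond. C1 is set by the chiral diene (alkenyl delivery to the Re face gives 1S); C4 should follow from C1 because the tertiary hydroxyl, pseudo-axial with CH2OBz equatorial, hydrogen-bonds and activates the s-cis formyl oxygen on its own face so that the new hydroxyl ends cis to it (4S); C3 is epimerisable and should settle trans-diequatorial to C4 (3R). The step needs chemoselectivity of the alkenylrhodium for the 1,2-dione over the enal and the benzoates (activated dione in excess, slow addition of 7), regioselectivity (the twofold symmetry of 3 makes both carbonyls equivalent and leaves C3 as the only enolisable carbon after the addition) and the addition-before-aldol order (the amine is held back until 7 is consumed).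

**Step 5**
Reactants: 9 [(1S,3R,4S)-3-(benzoyloxy)-1,4-dihydroxy-2-oxocyclohex-5-en-1-yl]methyl benzoate
Product: 10 [(1S,2S,3R,4S)-3-(benzoyloxy)-1,2,4-trihydroxycyclohex-5-en-1-yl]methyl benzoate
Conditions: NaBH4 (1.0 equiv.), CeCl3·7H2O (1.0 equiv.), MeOH/CH2Cl2 1:1, −78 °C; AcOH quench
Reagents that add atoms: none
Why: Luche-type hydride reduction of a cyclic α-hydroxy ketone: axial attack on the face anti to the pseudo-axial C1 hydroxyl (polar Felkin–Anh, no 1,3-diaxial hindrance) should give the equatorial 2S alcohol, cis to the C1 hydroxyl and trans to the C3 benzoate, while the isolated alkene and the benzoates should be untouched at −78 °C.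

**Compound list**
1 | 1,4-dibromobutane-2,3-dione | BrCC(=O)C(=O)CBr | starting material
2 | sodium benzoate | [Na+].[O-]C(=O)c1ccccc1 | starting material
3 | 2,3-dioxobutane-1,4-diyl dibenzoate | O=C(OCC(=O)C(=O)COC(=O)c1ccccc1)c1ccccc1 | intermediate
4 | 3,3-diethoxyprop-1-yne | C#CC(OCC)OCC | starting material
5 | pinacolborane (4,4,5,5-tetramethyl-1,3,2-dioxaborolane) | [H]B1OC(C)(C)C(C)(C)O1 | starting material
6 | (Z)-2-(3,3-diethoxyprop-1-en-1-yl)-4,4,5,5-tetramethyl-1,3,2-dioxaborolane | CCOC(OCC)/C=C\B1OC(C)(C)C(C)(C)O1 | intermediate
7 | (Z)-3-(4,4,5,5-tetramethyl-1,3,2-dioxaborolan-2-yl)prop-2-enal | O=C/C=C\B1OC(C)(C)C(C)(C)O1 | intermediate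
8 | (2Z,4S)-4-[(benzoyloxy)acetyl]-5-(benzoyloxy)-4-hydroxypent-2-enal | O=C(OC[C@@](O)(/C=C\C=O)C(=O)COC(=O)c1ccccc1)c1ccccc1 | intermediate (not isolated)
9 | [(1S,3R,4S)-3-(benzoyloxy)-1,4-dihydroxy-2-oxocyclohex-5-en-1-yl]methyl benzoate | O=C(OC[C@@]1(O)C=C[C@H](O)[C@@H](OC(=O)c2ccccc2)C1=O)c1ccccc1 | intermediate
10 | [(1S,2S,3R,4S)-3-(benzoyloxy)-1,2,4-trihydroxycyclohex-5-en-1-yl]methyl benzoate | O=C(OC[C@@]1(O)C=C[C@H](O)[C@@H](OC(=O)c2ccccc2)[C@@H]1O)c1ccccc1 | target

**Step count**
Total steps: 5. Longest linear sequence: 4 (steps 2, 3, 4, 5).

**Steps most likely to fail**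

Step 4 (proposed new method). The free formyl group of 7 may be attacked by the alkenylrhodium (self-addition and oligomerisation), the Z geometry may be lost on rhodium, or the aldol may run before the addition and erode the 1,4-induction from C1 to C4. The fallback separates the two bond formations with the aldehyde masked and sets out from 3 and 6. Rhodium-catalysed asymmetric 1,2-addition of 6 to 3 (catalyst of step 4, no amine) should give the acetal-protected tertiary alcohol (2S,3Z)-2-[(benzoyloxy)acetyl]-5,5-diethoxy-2-hydroxypent-3-en-1-yl benzoate F1. Amberlyst-15 in aqueous THF should then unmask the aldehyde to 8, isolated as its lactol [(2S)-2-[(benzoyloxy)acetyl]-5-hydroxy-2,5-dihydrofuran-2-yl]methyl benzoate F2. Soft enolisation with MgBr2·OEt2 and Et3N in CH2Cl2 at −20 °C, with magnesium bridging the tertiary oxygen and the formyl oxygen, should close the ring, and the route is rejoined at 9.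

Step 3. During acetal hydrolysis the tricoordinate boryl enal may isomerise from Z to E or lose boron by protodeboronation. The fallback sets out from 6 and changes the boron group before the aldehyde is unmasked. KHF2 in MeOH/H2O should give potassium (Z)-(3,3-diethoxyprop-1-en-1-yl)trifluoroborate F3. LiBF4 in wet MeCN should then cleave the acetal to potassium (Z)-(3-oxoprop-1-en-1-yl)trifluoroborate F4, a tetracoordinate, non-Lewis-acidic salt. F4 would take the place of 7 in the rhodium-catalysed addition–aldol (alkenyltrifluoroborates are established partners in such 1,2-additions), and the route is rejoined at 9.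

Step 5. Hydride may attack the other face of the C2 ketone (for example by delivery from a borate formed at the C1 hydroxyl), and the basic medium may cause benzoate migration or retro-aldol opening. The fallback sets out from 9 and replaces substrate control by catalyst control under slightly acidic conditions: Noyori asymmetric transfer hydrogenation with RuCl(p-cymene)[(S,S)-TsDPEN] or its antipode (the one matched to the 2S alcohol) in HCO2H/Et3N 5:2 at 0 °C. It gives 10 directly and forms no new compound (entry F0).

**Further compounds**
F1 | step 4 | (2S,3Z)-2-[(benzoyloxy)acetyl]-5,5-diethoxy-2-hydroxypent-3-en-1-yl benzoate | O=C(OC[C@@](O)(/C=C\C(OCC)OCC)C(=O)COC(=O)c1ccccc1)c1ccccc1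
F2 | step 4 | [(2S)-2-[(benzoyloxy)acetyl]-5-hydroxy-2,5-dihydrofuran-2-yl]methyl benzoate | O=C(OC[C@]1(C(=O)COC(=O)c2ccccc2)C=CC(O)O1)c1ccccc1
F3 | step 3 | potassium (Z)-(3,3-diethoxyprop-1-en-1-yl)trifluoroborate | [K+].CCOC(OCC)/C=C\[B-](F)(F)F
F4 | step 3 | potassium (Z)-(3-oxoprop-1-en-1-yl)trifluoroborate | [K+].O=C/C=C\[B-](F)(F)F
F0 | step 5 | none | none
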